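**Retrosynthetic overview**
1. Target ⇐ one global hydrogenation of a tri-O-benzyl pyrano-isoflavone, which removes three benzyl groups and saturates the 2H-chromene to the chroman.
2. Ring C and the C3–aryl bond ⇐ a one-flask palladium-catalysed α-C–H arylation/annulation (the new step) of an o-hydroxyaryl enaminone (ring A) with a 5-bromo-2H-chromene (ring B plus pyran ring).
3. Bromochromene ⇐ propargyl Claisen/electrocyclisation of the 1,1-dimethylpropargyl ether of 2-(benzyloxy)-5-bromophenol; the OBn group blocks one ortho carbon, so the pyran closes onto the carbon between O and Br.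
4. Ring order: ring A is bought (phloroacetophenone), the pyran ring on ring B is built first, ring C is closed in the new step, and the pyran ring is saturated last.

Assumption: the target has no stereocentre and no stereogenic double bond, so the achiral compound itself is the "single enantiomer" and no asymmetric step is needed.

**Route**

Step 1
Reactants: 1 1-(2,4,6-trihydroxyphenyl)ethan-1-one
Product: 2 1-[2,4-bis(benzyloxy)-6-hydroxyphenyl]ethan-1-one
Conditions: BnBr (2.05 equiv), K2CO3 (2.2 equiv), DMF, 0 °C to rt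
Reagents that add atoms: benzyl bromide, BrCc1ccccc1
Why: Williamson etherification alkylates two phenols, while the third hydroxyl is hydrogen-bonded to the ketone, is the least nucleophilic and stays free at two equivalents of BnBr.

Step 2
Reactants: 2 1-[2,4-bis(benzyloxy)-6-hydroxyphenyl]ethan-1-one
Product: 3 (E)-1-[2,4-bis(benzyloxy)-6-hydroxyphenyl]-3-(dimethylamino)prop-2-en-1-one
Conditions: DMF-DMA (3 equiv), toluene, 95 °C
Reagents that add atoms: N,N-dimethylformamide dimethyl acetal, COC(OC)N(C)C
Why: Amide-acetal condensation of the methyl ketone (enaminone formation), driven by loss of methanol, gives the thermodynamically favoured E-enaminone and leaves the chelated phenol free.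

Step 3
Reactants: 4 5-bromo-2-hydroxybenzaldehyde
Product: 5 2-(benzyloxy)-5-bromobenzaldehyde
Conditions: BnBr (1.1 equiv), K2CO3 (1.5 equiv), DMF, rt
Reagents that add atoms: benzyl bromide, BrCc1ccccc1
Why: Williamson etherification of the only phenol is clean and high-yielding.

Step 4
Reactants: 5 2-(benzyloxy)-5-bromobenzaldehyde
Product: 7 2-(benzyloxy)-5-bromophenol, via aryl formate 6 (not isolated)
Conditions: mCPBA (1.3 equiv), CH2Cl2, 0 °C to rt; aq. NaHCO3 wash, concentrate; then K2CO3 (0.2 equiv), MeOH, rt
Reagents that add atoms: mCPBA, OOC(=O)c1cccc(Cl)c1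
Why: Baeyer–Villiger (Dakin-type) oxidation in which the electron-rich o-alkoxyaryl group migrates in preference to hydride gives the aryl formate, which methanol transesterifies under catalytic carbonate.

Step 5
Reactants: 7 2-(benzyloxy)-5-bromophenol
Product: 8 1-(benzyloxy)-4-bromo-2-[(2-methylbut-3-yn-2-yl)oxy]benzene
Conditions: 3-chloro-3-methylbut-1-yne (1.5 equiv), K2CO3 (2 equiv), KI (10 mol %), CuI (5 mol %), acetone, reflux, N2
Reagents that add atoms: 3-chloro-3-methylbut-1-yne, CC(C)(Cl)C#C
Why: Copper-assisted Williamson-type O-propargylation, in which the tertiary propargylic chloride ionises through a copper acetylide and the phenoxide captures the tertiary carbon.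

Step 6
Reactants: 8 1-(benzyloxy)-4-bromo-2-[(2-methylbut-3-yn-2-yl)oxy]benzene
Product: 10 8-(benzyloxy)-5-bromo-2,2-dimethyl-2H-chromene, via allenylphenol 9 (not isolated)
Conditions: PhNEt2, 190 °C, 3 h
Reagents that add atoms: none
Why: The aromatic propargyl Claisen rearrangement ([3,3]-sigmatropic shift) can only deliver to the one free ortho carbon because the other carries OBn, and the allenylphenol then closes by 1,5-hydrogen shift and oxa-6π electrocyclisation to the chromene with bromine at C5.

Step 7
Reactants: 3 (E)-1-[2,4-bis(benzyloxy)-6-hydroxyphenyl]-3-(dimethylamino)prop-2-en-1-one; 10 8-(benzyloxy)-5-bromo-2,2-dimethyl-2H-chromene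
Product: 12 5,7-bis(benzyloxy)-3-[8-(benzyloxy)-2,2-dimethyl-2H-chromen-5-yl]-4H-chromen-4-one, via α-aryl enaminone 11 (not isolated)
Conditions: Pd(OAc)2 (5 mol %), XPhos (10 mol %), PivOH (30 mol %), K2CO3 (2.5 equiv), 1,4-dioxane, 100 °C, N2 sweep
Reagents that add atoms: none
Why: Proposed new method: zerovalent palladium formed from Pd(OAc)2/XPhos inserts into the C–Br bond of 10, the push–pull enaminone 3 (as its potassium phenoxide) attacks the divalent arylpalladium bromide through its nucleophilic α-carbon to give an iminium-stabilised σ-complex that pivalate deprotonates (concerted metalation–deprotonation), reductive elimination forms the C3–aryl bond of 11, and the phenoxide then adds to the β-carbon and expels Me2NH to close ring C, while the chelated, electron-poor phenoxide is a poor partner for competing C–O coupling; the closest known reaction types are palladium-catalysed direct C–H arylation of cyclic enaminones, ketone-enolate α-arylation with aryl bromides and the iodine-triggered enaminone-to-3-iodochromone annulation, and the untested part is running an aryl-bromide arylation and the annulation in one flask on an open-chain o-hydroxyaryl enaminone.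

Step 8
Reactants: 12 5,7-bis(benzyloxy)-3-[8-(benzyloxy)-2,2-dimethyl-2H-chromen-5-yl]-4H-chromen-4-one
Product: 13 5,7-dihydroxy-3-(8-hydroxy-2,2-dimethyl-3,4-dihydro-2H-chromen-5-yl)-4H-chromen-4-one
Conditions: H2 (1 atm), 10% Pd/C, EtOAc–MeOH 1:1, rt, stopped at full conversion
Reagents that add atoms: none
Why: Heterogeneous catalytic hydrogenation cleaves the three benzyl aryl ethers and saturates the cis-disubstituted styrenic pyran alkene quickly, whereas the trisubstituted vinylogous-ester C2=C3 bond of the isoflavone, shielded by the ortho-substituted aryl group, reacts far more slowly.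

**Compound list**
1 | 1-(2,4,6-trihydroxyphenyl)ethan-1-one | CC(=O)c1c(O)cc(O)cc1O | starting material
2 | 1-[2,4-bis(benzyloxy)-6-hydroxyphenyl]ethan-1-one | CC(=O)c1c(O)cc(OCc2ccccc2)cc1OCc1ccccc1 | intermediate
3 | (E)-1-[2,4-bis(benzyloxy)-6-hydroxyphenyl]-3-(dimethylamino)prop-2-en-1-one | CN(C)/C=C/C(=O)c1c(O)cc(OCc2ccccc2)cc1OCc1ccccc1 | intermediate
4 | 5-bromo-2-hydroxybenzaldehyde | O=Cc1cc(Br)ccc1O | starting material
5 | 2-(benzyloxy)-5-bromobenzaldehyde | O=Cc1cc(Br)ccc1OCc1ccccc1 | intermediate
6 | 2-(benzyloxy)-5-bromophenyl formate (aryl formate) | O=COc1cc(Br)ccc1OCc1ccccc1 | intermediate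
7 | 2-(benzyloxy)-5-bromophenol | Oc1cc(Br)ccc1OCc1ccccc1 | intermediate
8 | 1-(benzyloxy)-4-bromo-2-[(2-methylbut-3-yn-2-yl)oxy]benzene | C#CC(C)(C)Oc1cc(Br)ccc1OCc1ccccc1 | intermediate
9 | 6-(benzyloxy)-3-bromo-2-(3-methylbuta-1,2-dien-1-yl)phenol (allenylphenol) | CC(C)=C=Cc1c(Br)ccc(OCc2ccccc2)c1O | intermediate
10 | 8-(benzyloxy)-5-bromo-2,2-dimethyl-2H-chromene | CC1(C)C=Cc2c(Br)ccc(OCc3ccccc3)c2O1 | intermediate
11 | (E)-1-[2,4-bis(benzyloxy)-6-hydroxyphenyl]-2-[8-(benzyloxy)-2,2-dimethyl-2H-chromen-5-yl]-3-(dimethylamino)prop-2-en-1-one (α-aryl enaminone) | CN(C)/C=C(\c1ccc(OCc2ccccc2)c2OC(C)(C)C=Cc12)C(=O)c1c(O)cc(OCc2ccccc2)cc1OCc1ccccc1 | intermediate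
12 | 5,7-bis(benzyloxy)-3-[8-(benzyloxy)-2,2-dimethyl-2H-chromen-5-yl]-4H-chromen-4-one | CC1(C)C=Cc2c(-c3coc4cc(OCc5ccccc5)cc(OCc5ccccc5)c4c3=O)ccc(OCc3ccccc3)c2O1 | intermediate
13 | 5,7-dihydroxy-3-(8-hydroxy-2,2-dimethyl-3,4-dihydro-2H-chromen-5-yl)-4H-chromen-4-one (CNP0078088.0, achiral) | CC1(C)CCc2c(-c3coc4cc(O)cc(O)c4c3=O)ccc(O)c2O1 | target

**Totals**
Total step count: 8. Longest linear sequence: 6 steps (4 → 5 → 7 → 8 → 10 → 12 → 13, steps 3 to 8); the ring A branch (steps 1 and 2) joins at step 7.

**Three steps most likely to fail**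

Risk 1, step 7 (the proposed new arylation/annulation). Likely failure modes are ring closure of 3 to the 3-unsubstituted chromone before arylation, O-arylation of the phenoxide, and protodebromination of the hindered, electron-rich bromide 10. The fallback uses known chemistry, sets out from 3 and 10 and comes back at 12. Enaminone 3 is cyclised with I2 (CHCl3, rt) to 5,7-bis(benzyloxy)-3-iodo-4H-chromen-4-one F1. Bromide 10 is borylated (B2pin2, PdCl2(dppf), KOAc, 1,4-dioxane, 90 °C) to 2-[8-(benzyloxy)-2,2-dimethyl-2H-chromen-5-yl]-4,4,5,5-tetramethyl-1,3,2-dioxaborolane F2. Suzuki–Miyaura coupling of the two (PdCl2(dppf), aq. Na2CO3, 1,4-dioxane, 80 °C) then gives 12.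

Risk 2, step 8 (global hydrogenation). The risk is over-reduction of the isoflavone C2=C3 bond to the isoflavanone, or a stalled debenzylation. The fallback separates the two reductive jobs and removes the benzyl groups without hydrogen; it sets out from 12 and comes back at 13. The pyran alkene alone is hydrogenated homogeneously (H2 1 atm, RhCl(PPh3)3 5 mol %, benzene–EtOH, rt), which does not touch benzyl ethers or the hindered conjugated C2=C3 bond, to give 5,7-bis(benzyloxy)-3-[8-(benzyloxy)-2,2-dimethyl-3,4-dihydro-2H-chromen-5-yl]-4H-chromen-4-one F3. The three benzyl ethers are then cleaved with BCl3 and pentamethylbenzene (CH2Cl2, −78 °C) to give 13.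

Risk 3, step 6 (Claisen/electrocyclisation onto the crowded carbon between O and Br at 190 °C). The risk is a sluggish rearrangement or decomposition at that temperature. The fallback builds the pyran ring from an ortho-formyl group and not by a sigmatropic shift; it sets out from 7 and comes back at 10. Ortho-specific formylation of 7 (MgCl2, Et3N, paraformaldehyde, MeCN, reflux) gives 3-(benzyloxy)-6-bromo-2-hydroxybenzaldehyde F4. Addition of 2-methylprop-1-enylmagnesium bromide (2.2 equiv, THF, 0 °C) gives rac-6-(benzyloxy)-3-bromo-2-(1-hydroxy-3-methylbut-2-en-1-yl)phenol F5, whose carbinol stereocentre is lost in the next operation. Warming F5 with PPTS in toluene (80 °C) effects dehydrative cyclisation to 10.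

Further compounds
F1 | step 7 | 5,7-bis(benzyloxy)-3-iodo-4H-chromen-4-one | O=c1c(I)coc2cc(OCc3ccccc3)cc(OCc3ccccc3)c12
F2 | step 7 | 2-[8-(benzyloxy)-2,2-dimethyl-2H-chromen-5-yl]-4,4,5,5-tetramethyl-1,3,2-dioxaborolane | CC1(C)C=Cc2c(B3OC(C)(C)C(C)(C)O3)ccc(OCc3ccccc3)c2O1
F3 | step 8 | 5,7-bis(benzyloxy)-3-[8-(benzyloxy)-2,2-dimethyl-3,4-dihydro-2H-chromen-5-yl]-4H-chromen-4-one | CC1(C)CCc2c(-c3coc4cc(OCc5ccccc5)cc(OCc5ccccc5)c4c3=O)ccc(OCc3ccccc3)c2O1
F4 | step 6 | 3-(benzyloxy)-6-bromo-2-hydroxybenzaldehyde | O=Cc1c(Br)ccc(OCc2ccccc2)c1O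
F5 | step 6 | rac-6-(benzyloxy)-3-bromo-2-(1-hydroxy-3-methylbut-2-en-1-yl)phenol | CC(C)=CC(O)c1c(Br)ccc(OCc2ccccc2)c1O
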